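## Structural features

The target is a sulfated hydroquinone hexaprenoid with two carbocyclic domains: an octalin (rings B and C, fused through the tetrasubstituted C5=C10 alkene) and a separate methylidenecyclohexanol (ring A), joined by a two-carbon tether from the quaternary C4 of ring B to C1′ of ring A. The arene hangs from C9 of ring C through a methylene. The octalin carries three stereocentres, two of them quaternary (C4: methyl and tether; C9: methyl and arylmethyl), with C8 (methyl, hydrogen) next to C9; C4 and C9 lie at opposite ends of the alkene with no hydrogen-bearing centre between them. Ring A holds three contiguous stereocentres, C1′ (tether), C2′ (quaternary: methyl and homoprenyl) and C3′ (secondary alcohol), with hydroxyl, methyl and tether on one face and the homoprenyl chain on the other. The tether insulates this triad from the octalin, so each domain needs its own source of absolute configuration. Fragile elements are the aryl sulfate monoester (acid-labile, very polar), the hydroquinone behind it (air oxidation), the exocyclic methylene (acid isomerisation) and three further alkenes, which rule out hydrogenation and strong acid late in the route. The real difficulty is the pair of quaternary centres flanking a tetrasubstituted alkene, together with placing one sulfate on one of two phenolic oxygens. The feature exploited is that rings B and C are a 4,9-friedo-drimane. Returning the C9 methyl to C10 and the C8 hydrogen to C9 uncovers an ordinary trans-decalin with a C8 exocyclic methylene, an equatorial C9 arylmethyl group and a C4 quaternary carbon next to C3. That decalin is the chair–chair fold of an aryl-capped (E,E)-diene chain initiated at the α-carbon of an α-methyl β-keto ester, with the C4–C5 and C9–C10 bonds formed in the cascade.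

## Logic of the disconnections

37 ⇒ 36. Bond cut: the O–Si bond at C3′. The hydroxyl stays masked until the sulfate is on, because a free secondary alcohol would compete for the sulfating agent; only the two phenolic oxygens then have to be told apart. Demand: a deprotection that an aryl sulfate and an exocyclic alkene tolerate, hence fluoride and not acid.

36 ⇒ 34 (through 35). Bonds cut: the aryl O–S bond, then the two phenolic O–H bonds back to the quinone. The sulfate comes last among the heavy-atom changes, so every earlier intermediate is neutral and chromatographable; the quinone is the stable storage form of air-sensitive 35. Demand: sulfation of 35 only at the oxygen remote from the side chain.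

34 ⇒ 33. Bonds cut: the two quinone C=O bonds, traced back to aryl O–CH3 ethers. Methyl ethers are the one phenol mask that lasts through aryl-metal, radical, hydride, Lewis acid and ylide steps, so a single inert arene runs from step 1 to step 20. Demand: an oxidant that takes the 1,4-dimethoxyarene before any of the four alkenes.

33 ⇒ 32. Bond cut: C6′=CH2. A carbonyl at C6′ makes C1′ reachable by enolate chemistry and correctable by epimerisation. Demand: olefination of a hindered, α-branched ketone without loss of the C1′ configuration.

32 ⇒ 31 ⇒ 29 ⇒ 25 + 27 + 21. Bonds cut: T2–C1′ and C2′–homoprenyl (the T2–O bond and the C1′=T2 unsaturation are adjustments on the way). This is the only point where the two halves meet, so the cut divides the molecule into an octalin aldehyde and a six-membered ring with one stereocentre, each with its own absolute configuration. Gain: three ring A stereocentres are reduced to one silyloxy-bearing centre. Demand: conjugate addition anti to the silyloxy group at a β,β-disubstituted enone, an enolate that adds to an enolisable aldehyde, and control of C1′ when it is protonated on going from 31 to 32.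

25 ⇒ 24 ⇒ 23 ⇒ 22. Bonds cut: the ring C=O (back to an allylic CH2), O–Si, and the carbinol C–H. Gain: an achiral commercial enone. Demand: enantioselective 1,2-reduction and an allylic oxidation that finds the one methylene.

21 ⇒ 19 (through 20). Bond cut: the T2=O bond, back to a terminal alkyne. The alkyne holds T2 in a form inert to the acid needed one step earlier. Demand: hydroboration of the alkyne only.

19 ⇒ 18. Bonds cut: C9–CH3 and C8–H (returned to C10 and C9), with the alkene moved from C5=C10 to C8=CH2. This cut removes the real problem: two quaternary centres across a tetrasubstituted alkene become one quaternary centre and the ring fusion of an ordinary trans-decalin. Demand: a cationic cascade in which both shifts are suprafacial and which ends with loss of H-5; the C4 arm must be inert to cations.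

18 ⇒ 17 ⇒ 16 ⇒ 14 ⇒ 13 ⇒ 12. Bonds cut: the C≡C bond to T2 (one carbon removed), then functional-group changes only: C3–H back to C3–O, and the carbinol carbons back to ketone and ester. Gain: the oxygen pattern of a β-keto ester, the polar handle that initiates the key step. Demand: deoxygenation at C3 without protecting-group traffic and without disturbing the exocyclic alkene.

12 ⇒ 11. Bonds cut: C4–C5 and C9–C10. Two rings and four stereocentres (C4, C5, C9, C10) are exchanged for two (E)-alkenes and a removable auxiliary. Demand: chair–chair folding, axial ester, facial control at C4 by the auxiliary, and termination to an alkene at C8.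

11 ⇒ 6 + 9 (through 10), and 9 ⇒ 7 + 8. Bonds cut: the CH2–CH2 bond γ to the ketone; the ester C–O bond. Gain: a C12 allylic bromide and a four-carbon keto ester. Demand: alkylation at the terminal carbon of the dianion only.

6 ⇒ 5 ⇒ 4 ⇒ 1 + 2 (through 3). Bonds cut: C–Br, the C–O bond at the terminal (E)-methyl, and the aryl–CH2 bond. Gain: two commercial pieces. Demand: allylic substitution without transposition, and oxidation of the terminal (E)-methyl only.

## Other disconnections considered

Alternative 1: The cut removes ring C through its C9–C10 and C7–C8 bonds and leads to diene A1 (a 1-vinylcyclohexene whose C4 already carries methyl and a silyloxyethyl arm) and tiglic aldehyde A2. Forward, a cationic oxazaborolidine protonated by HNTf2 would activate A2, and [4+2] addition would give aldehyde A3. The cis relationship of the C8 and C9 methyls would come from the (E)-dienophile, and the regiochemistry from bonding of its β-carbon to the vinyl terminus.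
- In its favour: the C8/C9 pair is made directly and suprafacially, enantiocontrol is catalytic, and the two-carbon tether is present from the start.
- Against it here: A1 must already contain the C4 quaternary stereocentre, which sits next to the diene, so every approach is a case of matched or mismatched double induction. A2 is a trisubstituted, α-branched and therefore sluggish dienophile that must form a quaternary carbon at the more hindered diene terminus. A3 is still two tasks from the octalin: migration of the C5=C6 alkene into the ring fusion, and conversion of a neopentyl aldehyde into an arylmethyl group.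
- Comparison: structurally it solves C8/C9 but not C4, whereas the radical cascade sets C4 and, through C9/C10, both other centres. Mechanistically it is a concerted, catalyst-controlled process against a stoichiometric, auxiliary-controlled radical chain; on catalytic asymmetry, the absence of a stoichiometric metal oxidant and the absence of a cationic rearrangement the alternative is the better. On the tether it is also better, since the chosen route spends steps 10, 11 and 13 on adding T2. On step economy the two are judged about equal once the synthesis of enantiopure A1 and the adjustments after the cycloaddition are counted.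

Alternative 2: The cut lies in the other half of the molecule: the C2′–homoprenyl bond and the T2–C1′ bond, giving enone 25, Grignard reagent 27 and octalin aldehyde 21. Forward, copper-catalysed conjugate addition of 27 to 25 is followed by aldol capture of the magnesium enolate by 21, giving adduct A4 with the whole carbon skeleton; no ring closes.
- In its favour: it is the most convergent way to join the halves, it derives C2′ from the silyloxy centre, and it uses the aldehyde oxidation level at T2 that alkyne hydroboration delivers directly.
- Against it: it presupposes 21, so the harder problem (C4, C8, C9 and the tetrasubstituted alkene) is untouched. It leaves a hydroxyl on T2 and a ketone on C6′ that cost three further steps. The C1′ configuration drawn for A4 is not secure, because axial attack on the enolate opposite to its axial C2′ methyl would place the new bond cis to the homoprenyl chain.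
- Comparison: the two are not rivals, since they address different rings. The chosen route adopts this coupling as step 17 (A4 is 29) and so equals the alternative on ring A, while removing the stereochemical doubt by erasing C1′ in step 18 and resetting it by protonation in step 19. As the strategic centre of a synthesis the coupling is the better in convergence. It forms two bonds and at most three stereocentres with no ring, against two bonds, two rings and four stereocentres for the radical cascade, and it needs a separate answer for the octalin.

Alternative 3: The cut is the single C9–C10 bond of ring C, giving enol triflate A5, in which ring B, the C4 quaternary centre (methyl and vinyl), the C8 methyl centre and a tethered trisubstituted styrene are already present. Forward, Pd(OAc)2 with a chiral bisphosphine would give zerovalent palladium, which adds oxidatively to the triflate. The alkenylpalladium would insert the styrene in a 6-exo mode to create the C9 quaternary carbon. The benzylic alkylpalladium, which has no β-hydrogen on C9, would be reduced by HCO2Na to give vinyl octalin A6.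
- In its favour: the tetrasubstituted alkene is formed in its final place, so no hydride–methyl shift is needed; the metal is catalytic; A6 is two operations (hydroboration of the vinyl group, oxidation) from aldehyde 21.
- Against it here: A5 has to carry two stereocentres (C4 and C8) that are remote from one another across a flexible chain and must each be set by a separate asymmetric step. The insertion forms a quaternary carbon beside a tertiary one at a trisubstituted alkene, where reduction of the alkenylpalladium by formate before insertion is a real competitor. The configuration at C9 depends on how ligand control and the two existing centres combine.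
- Comparison: the alternative is the better on where the alkene ends up and on the absence of cationic chemistry. It is equal in delivering an intermediate that enters the same endgame (A6 joins the route at 21). It is weaker in that its key step builds one bond, one ring and one stereocentre against two, two and four, so more of the stereochemical work moves into a longer precursor synthesis, whereas the chosen cascade starts from an achiral chain made in three steps.

Key step: step 6

Remarks on the chemistry:
- Locants: decalin and octalin carbons carry drimane numbers (C4 = quaternary carbon with the one-carbon arm, C5/C10 = ring fusion, C9 = carbon bearing the arylmethyl group; β = face of the C10 methyl of the decalin). Ring A carbons are C1′ (CH joined to the tether), C2′ (quaternary), C3′ (carbinol) to C6′ (carbonyl or methylidene carbon). Tether carbons are T1 (on C4) and T2 (on C1′).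
- Assumption: the hydrogen sulfate is drawn as the free acid; it is taken to be generated by cation exchange in the last operation and stored as its sodium salt.
- Assumption: the (−)-auxiliary is taken to shield the face of the C4 radical that leads to the 4β-ester, 10β-methyl series, by analogy with aryl-terminated substrates of the same type; were the sense opposite, (+)-8-phenylmenthol would be used with no other change.
- The constitution and configuration of 11 and 12 were re-derived atom by atom against the target (4β arm, 8β- and 9β-methyl after the shifts) and need no correction.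

## Steps

Step 1
Reactants: 1 2-bromo-1,4-dimethoxybenzene; 2 geranyl bromide
Product: 4 2-[(2E)-3,7-dimethylocta-2,6-dien-1-yl]-1,4-dimethoxybenzene, via 2,5-dimethoxyphenylmagnesium bromide 3 (not isolated)
Conditions: Mg, THF, 40 °C; then 2, Li2CuCl4 (3 mol%), THF, −10 °C
Reagents that add atoms: none
Why: Copper-catalysed cross-coupling of an aryl Grignard reagent with a primary allylic bromide; aryl nucleophiles favour attack at the unrearranged primary carbon, and the (E)-alkene is not touched.

Step 2
Reactants: 4 2-[(2E)-3,7-dimethylocta-2,6-dien-1-yl]-1,4-dimethoxybenzene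
Product: 5 (2E,6E)-8-(2,5-dimethoxyphenyl)-2,6-dimethylocta-2,6-dien-1-ol
Conditions: SeO2 (0.3 equiv), t-BuOOH (3 equiv), CH2Cl2, 0 °C → rt
Reagents that add atoms: selenium dioxide, O=[Se]=O (transfers the oxygen); tert-butyl hydroperoxide, CC(C)(C)OO (terminal source of that oxygen)
Why: Riley allylic oxidation (ene reaction, then [2,3]-shift) is selective for the (E)-methyl of the terminal trisubstituted alkene of polyprenyl chains; the internal alkene is flanked by the bulkier benzylic arm and should react more slowly.

Step 3
Reactants: 5 (2E,6E)-8-(2,5-dimethoxyphenyl)-2,6-dimethylocta-2,6-dien-1-ol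
Product: 6 2-[(2E,6E)-8-bromo-3,7-dimethylocta-2,6-dien-1-yl]-1,4-dimethoxybenzene
Conditions: PBr3 (0.4 equiv), Et2O, −10 °C
Reagents that add atoms: phosphorus tribromide, BrP(Br)Br
Why: Bromide displaces the phosphite ester of the primary allylic alcohol at low temperature with retention of alkene geometry.

Step 4
Reactants: 7 ethyl 2-methylacetoacetate; 8 (−)-8-phenylmenthol
Product: 9 (1R,2S,5R)-5-methyl-2-(2-phenylpropan-2-yl)cyclohexyl 2-methyl-3-oxobutanoate (both epimers at the acyl α-carbon)
Conditions: DMAP (0.3 equiv), toluene, reflux, EtOH distilled off
Reagents that add atoms: none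
Why: DMAP-catalysed transesterification of a β-keto ester, driven by removal of ethanol; the α-centre of the acyl part is left as a mixture because step 6 destroys it.

Step 5
Reactants: 9 8-phenylmenthyl 2-methyl-3-oxobutanoate; 6 2-[(2E,6E)-8-bromo-3,7-dimethylocta-2,6-dien-1-yl]-1,4-dimethoxybenzene
Product: 11 8-phenylmenthyl (6E,10E)-12-(2,5-dimethoxyphenyl)-2,6,10-trimethyl-3-oxododeca-6,10-dienoate, via sodium lithium dianion 10 (not isolated)
Conditions: NaH, THF, 0 °C; n-BuLi, 0 °C; then 6, 0 °C → rt
Reagents that add atoms: none
Why: Dianion alkylation of a β-keto ester: the more basic terminal carbanion reacts with the allylic bromide by SN2 and the α-methyl centre stays unalkylated; both alkene geometries are carried over.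

Step 6
Reactants: 11 8-phenylmenthyl (6E,10E)-12-(2,5-dimethoxyphenyl)-2,6,10-trimethyl-3-oxododeca-6,10-dienoate
Product: 12 8-phenylmenthyl 9β-(2,5-dimethoxybenzyl)-4α,10β-dimethyl-8-methylidene-3-oxo-5α-decalin-4β-carboxylate (trans fusion, 9α-H)
Conditions: Mn(OAc)3·2H2O (2.2 equiv), Cu(OAc)2·H2O (1.0 equiv), degassed AcOH, 25 °C
Reagents that add atoms: none
Why: Trivalent manganese enolises the α-methyl β-keto ester and oxidises it to the tertiary C4 radical, which adds to the nearer (E)-alkene at its CH terminus (6-endo-trig, C4–C5 bond, ring B); the tertiary C10 radical so formed adds in the same way to the second (E)-alkene (6-endo-trig, C10–C9 bond, ring C). The final tertiary C8 radical is captured by divalent copper and the alkylcopper loses a β-hydrogen from the methyl group, which gives the exocyclic alkene and ends the chain. The closest known reaction type is the oxidative free-radical polyene cyclisation of α-substituted β-keto esters to trans-decalins. C5 and C10 follow from the first (E)-alkene in a chair transition state (trans fusion, angular methyl), and C9 from the second (E)-alkene in the second chair (arylmethyl equatorial). The relative configuration at C4 comes from the preference of such radicals to cyclise with the ketone in the ring and the ester axial, on the face of the C10 methyl. The absolute sense comes from the 8-phenylmenthyl group, whose phenyl ring lies over one face of the planar dicarbonyl radical so that the alkene is engaged on the open face. The step needs endo over exo closure (secured by the trisubstituted alkenes, attacked at the less substituted carbon to give tertiary radicals), oxidation of the last radical faster than its attack on the arene (secured by a full equivalent of the copper salt) and no further oxidation of the product (secured by its quaternary α-carbon); regioisomeric alkene terminations would be harmless, since all of them pass through the same C8 cation in step 12.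

Step 7
Reactants: 12 8-phenylmenthyl decalin keto ester
Product: 13 9β-(2,5-dimethoxybenzyl)-4β-(hydroxymethyl)-4α,10β-dimethyl-8-methylidene-5α-decalin-3β-ol
Conditions: LiAlH4, THF, 0 °C → reflux
Reagents that add atoms: none
Why: Hydride reduction of both ketone and hindered ester; attack at C3 from the α face should give the equatorial 3β-alcohol, whose configuration is of no consequence, and the auxiliary 8 is recovered as the alcohol.

Step 8
Reactants: 13 decalin 3β,4β-CH2 diol
Product: 14 cyclic thionocarbonate (1,3-dioxane-2-thione) bridging O3 and the C4 CH2O of 13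
Conditions: 1,1′-thiocarbonyldiimidazole, DMAP (cat.), toluene, 90 °C
Reagents that add atoms: 1,1′-thiocarbonyldiimidazole, S=C(n1ccnc1)n1ccnc1
Why: The cis-disposed 3β-hydroxyl and 4β-hydroxymethyl close readily to the six-membered thionocarbonate (thiocarbonyl transfer), so no selective protection is needed.

Step 9
Reactants: 14 cyclic thionocarbonate
Product: 16 [9β-(2,5-dimethoxybenzyl)-4α,10β-dimethyl-8-methylidene-5α-decalin-4β-yl]methanol, via S-tributylstannyl thiocarbonate 15 (not isolated)
Conditions: Bu3SnH, AIBN (cat.), toluene, 110 °C; then K2CO3 (cat.), MeOH, rt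
Reagents that add atoms: none
Why: Barton–McCombie-type deoxygenation of a cyclic thionocarbonate: the stannyl radical adds to sulfur and the ring opens at the C3–O bond, which gives the secondary and not the neopentyl primary radical; hydrogen transfer and methanolysis of the remaining thiocarbonate release the primary alcohol.

Step 10
Reactants: 16 decalin 4β-methanol
Product: 17 9β-(2,5-dimethoxybenzyl)-4α,10β-dimethyl-8-methylidene-5α-decalin-4β-carbaldehyde
Conditions: DMP, CH2Cl2, rt
Reagents that add atoms: none
Why: Dess–Martin oxidation of a neopentyl primary alcohol to a non-enolisable aldehyde under near-neutral conditions that leave the exocyclic alkene in place.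

Step 11
Reactants: 17 decalin 4β-carbaldehyde
Product: 18 4β-ethynyl-9β-(2,5-dimethoxybenzyl)-4α,10β-dimethyl-8-methylidene-5α-decalin
Conditions: dimethyl (1-diazo-2-oxopropyl)phosphonate, K2CO3, MeOH, rt
Reagents that add atoms: dimethyl (1-diazo-2-oxopropyl)phosphonate, COP(=O)(OC)C(=[N+]=[N-])C(C)=O
Why: Ohira–Bestmann (Seyferth–Gilbert) homologation: the diazophosphonate anion gives an alkylidene carbene that rearranges by 1,2-hydrogen shift to the terminal alkyne; the aldehyde has no α-hydrogen, so nothing can epimerise. The new carbon is T2, held in a form inert to the acid of step 12.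

Step 12
Reactants: 18 4β-ethynyl decalin with C8 exocyclic methylene
Product: 19 4β-ethynyl-9α-(2,5-dimethoxybenzyl)-4α,8β,9β-trimethyl-Δ5(10)-octalin
Conditions: BF3·OEt2 (3 equiv), CH2Cl2, −50 → −5 °C
Reagents that add atoms: none
Why: Wagner–Meerwein cascade of the type known for 9-arylmethyl drimenes: protonation of the methylene gives the C8 cation, the 9α-hydrogen shifts to C8 (leaving the methyl β), the 10β-methyl shifts to the β face of C9 (pushing the arylmethyl group to α), and loss of H-5 gives the tetrasubstituted alkene. Both shifts are suprafacial and anti-periplanar in the chair, so C8 and C9 are fixed by the configurations set in step 6; C4 is not involved and the alkyne is too poor a nucleophile to intercept.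

Step 13
Reactants: 19 4β-ethynyl octalin
Product: 21 2-[9α-(2,5-dimethoxybenzyl)-4α,8β,9β-trimethyl-Δ5(10)-octalin-4β-yl]acetaldehyde, via alkenyldicyclohexylborane 20 (not isolated)
Conditions: (c-C6H11)2BH (preformed), THF, 0 °C; then H2O2, aq. NaHCO3, 0 °C
Reagents that add atoms: hydrogen peroxide, OO
Why: Hydroboration of a terminal alkyne with a dialkylborane is anti-Markovnikov and stops at the alkenylborane; the tetrasubstituted alkene is inert, and buffered oxidation gives the enol and hence the aldehyde.

Step 14
Reactants: 22 2-methylcyclohex-2-en-1-one
Product: 23 (S)-2-methylcyclohex-2-en-1-ol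
Conditions: (R)-2-methyl-CBS-oxazaborolidine (10 mol%), BH3·SMe2, THF, −20 °C
Reagents that add atoms: none
Why: Corey–Bakshi–Shibata reduction; with the 2-methylalkenyl arm as the large group the (R)-catalyst should deliver hydride to the face that gives the (S)-allylic alcohol, the source of C3′.

Step 15
Reactants: 23 (S)-2-methylcyclohex-2-en-1-ol
Product: 24 (S)-tert-butyldimethyl[(2-methylcyclohex-2-en-1-yl)oxy]silane
Conditions: TBSCl, imidazole, DMF, rt
Reagents that add atoms: tert-butyldimethylsilyl chloride, CC(C)(C)[Si](C)(C)Cl
Why: Standard silylation of a secondary allylic alcohol; the silyl ether later directs the conjugate addition and masks the hydroxyl up to the last step.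

Step 16
Reactants: 24 silyl ether of (S)-2-methylcyclohex-2-en-1-ol
Product: 25 (S)-4-(tert-butyldimethylsilyloxy)-3-methylcyclohex-2-en-1-one
Conditions: Rh2(cap)4 (dirhodium tetracaprolactamate, 1 mol%), t-BuOOH (5 equiv), K2CO3 (0.5 equiv), CH2Cl2, rt
Reagents that add atoms: tert-butyl hydroperoxide, CC(C)(C)OO
Why: Metal-catalysed allylic C–H oxidation by the tert-butylperoxyl radical chain at the only allylic methylene; the other allylic sites are a methyl group and a methine shielded by the silyl group, and the stereocentre is not touched.

Step 17
Reactants: 25 (S)-4-(tert-butyldimethylsilyloxy)-3-methylcyclohex-2-en-1-one; 26 5-bromo-2-methylpent-2-ene; 21 octalin acetaldehyde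
Product: 29 ring A β-hydroxy ketone joined through CH(OH)–CH2 to C4 of the octalin, via homoprenylmagnesium bromide 27 (not isolated), via bromomagnesium enolate 28 (not isolated)
Conditions: 26, Mg, THF; CuBr·SMe2 (10 mol%), 25, THF, −40 °C; then 21, −78 °C; aq. NH4Cl
Reagents that add atoms: none
Why: Copper-catalysed conjugate addition of a Grignard reagent to a γ-silyloxy enone occurs anti to the silyloxy group and sets the quaternary C2′ with homoprenyl trans to oxygen; the regiodefined magnesium enolate then adds to the aldehyde (three-component conjugate addition–aldol). The configurations at C1′ and at the carbinol carbon are erased in step 18.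

Step 18
Reactants: 29 ring A β-hydroxy ketone
Product: 31 alkylidene ketone with a C1′=T2 double bond (either alkene isomer), via mesylate 30 (not isolated)
Conditions: MsCl, Et3N, CH2Cl2, 0 °C; then DBU, rt
Reagents that add atoms: none
Why: Mesylation and DBU-induced E1cB elimination give the conjugated enone; both alkene isomers converge in the next step.

Step 19
Reactants: 31 alkylidene ketone
Product: 32 ring A ketone with saturated tether (tether at C1′ cis to the C2′ methyl and trans to homoprenyl)
Conditions: [(Ph3P)CuH]6 (0.5 equiv), H2O (3 equiv), THF, rt; then NaOMe (cat.), MeOH, rt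
Reagents that add atoms: none
Why: Conjugate reduction by the phosphine-stabilised copper hydride is specific for the enone among five alkenes; protonation of the enolate from the face opposite to the axial C2′ methyl and base equilibration should both favour the epimer in which tether, homoprenyl and silyloxy groups are all equatorial.

Step 20
Reactants: 32 ring A ketone
Product: 33 C6′-methylidene compound (bis-methyl ether and C3′ silyl ether of the desulfated target)
Conditions: Ph3PCH3Br, KOt-Bu, toluene, rt → 80 °C
Reagents that add atoms: methyltriphenylphosphonium bromide, C[P+](c1ccccc1)(c1ccccc1)c1ccccc1.[Br-]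
Why: Wittig methylenation with excess ylide at elevated temperature, as used for hindered α-branched cyclohexanones; any epimerisation under the basic conditions feeds the favoured C1′ epimer, and C1′ is fixed once the ketone is gone.

Step 21
Reactants: 33 C6′-methylidene bis-methyl ether
Product: 34 2-substituted 1,4-benzoquinone carrying the full terpenoid side chain (C3′ silyl ether)
Conditions: (NH4)2Ce(NO3)6 (2.5 equiv), MeCN/H2O (3:1), 0 °C
Reagents that add atoms: water, O
Why: Oxidative demethylation of a 1,4-dimethoxyarene by tetravalent cerium (two one-electron oxidations with attack of water); the arene should be oxidised far more readily than the alkenes, and the hindered silyl ether should survive the short reaction at 0 °C.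

Step 22
Reactants: 34 quinone
Product: 36 C3′ O-silyl ether of the target hydrogen sulfate, via hydroquinone 35 (not isolated)
Conditions: Na2S2O4, THF/H2O, rt; then SO3·pyridine (1.2 equiv), pyridine, 0 °C
Reagents that add atoms: sulfur trioxide–pyridine complex, [O-]S(=O)(=O)[n+]1ccccc1
Why: Dithionite reduces the quinone to the hydroquinone, which is sulfated at the hydroxyl remote from the side chain; the hydroxyl ortho to the neopentyl-type substituent is shielded and the ring A hydroxyl is still silylated.

Step 23
Reactants: 36 C3′ O-silyl ether of the target
Product: 37 4-hydroxy-3-{[(1R,2S,5R)-5-{2-[(1R,2S,3S)-3-hydroxy-2-methyl-6-methylidene-2-(4-methylpent-3-en-1-yl)cyclohexyl]ethyl}-1,2,5-trimethyl-1,2,3,4,5,6,7,8-octahydronaphthalen-1-yl]methyl}phenyl hydrogen sulfate (CNP0426156.3)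
Conditions: TBAF, THF, 45 °C; then cation-exchange resin (H+ form), MeOH, 0 °C
Reagents that add atoms: none
Why: Fluoride-induced cleavage of the silyl ether; aryl sulfate monoesters are stable to fluoride and base, and no acid meets the exocyclic alkene until the brief cold cation exchange.

## Compound list

1 | 2-bromo-1,4-dimethoxybenzene | COc1ccc(OC)c(Br)c1 | starting material
2 | geranyl bromide, (2E)-1-bromo-3,7-dimethylocta-2,6-diene | CC(C)=CCC/C(C)=C/CBr | starting material
3 | 2,5-dimethoxyphenylmagnesium bromide | COc1ccc(OC)c([Mg]Br)c1 | intermediate (not isolated)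
4 | 2-[(2E)-3,7-dimethylocta-2,6-dien-1-yl]-1,4-dimethoxybenzene | COc1ccc(OC)c(C/C=C(\C)CCC=C(C)C)c1 | intermediate
5 | (2E,6E)-8-(2,5-dimethoxyphenyl)-2,6-dimethylocta-2,6-dien-1-ol | COc1ccc(OC)c(C/C=C(\C)CC/C=C(\C)CO)c1 | intermediate
6 | 2-[(2E,6E)-8-bromo-3,7-dimethylocta-2,6-dien-1-yl]-1,4-dimethoxybenzene | COc1ccc(OC)c(C/C=C(\C)CC/C=C(\C)CBr)c1 | intermediate
7 | ethyl 2-methylacetoacetate (ethyl 2-methyl-3-oxobutanoate) | CCOC(=O)C(C)C(C)=O | starting material
8 | (−)-8-phenylmenthol, (1R,2S,5R)-5-methyl-2-(2-phenylpropan-2-yl)cyclohexan-1-ol | O[C@@H]1C[C@H](C)CC[C@H]1C(C)(C)c1ccccc1 | starting material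
9 | (1R,2S,5R)-5-methyl-2-(2-phenylpropan-2-yl)cyclohexyl 2-methyl-3-oxobutanoate, both epimers at the acyl α-carbon | CC(=O)C(C)C(=O)O[C@@H]1C[C@H](C)CC[C@H]1C(C)(C)c1ccccc1 | intermediate
10 | sodium lithium dianion (bis-enolate) of 9 | [Na+].[Li+].C=C([O-])C(C)=C([O-])O[C@@H]1C[C@H](C)CC[C@H]1C(C)(C)c1ccccc1 | intermediate (not isolated)
11 | 8-phenylmenthyl (6E,10E)-12-(2,5-dimethoxyphenyl)-2,6,10-trimethyl-3-oxododeca-6,10-dienoate, both epimers at C2 | COc1ccc(OC)c(C/C=C(\C)CC/C=C(\C)CCC(=O)C(C)C(=O)O[C@@H]2C[C@H](C)CC[C@H]2C(C)(C)c2ccccc2)c1 | intermediate
12 | 8-phenylmenthyl 9β-(2,5-dimethoxybenzyl)-4α,10β-dimethyl-8-methylidene-3-oxo-5α-decalin-4β-carboxylate; trans fusion, axial ester, equatorial arylmethyl | O=C(O[C@@H]1C[C@H](C)CC[C@H]1C(C)(C)c1ccccc1)[C@@]1(C)C(=O)CC[C@@]2(C)[C@H]1CCC(=C)[C@@H]2Cc1cc(OC)ccc1OC | intermediate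
13 | 9β-(2,5-dimethoxybenzyl)-4β-(hydroxymethyl)-4α,10β-dimethyl-8-methylidene-5α-decalin-3β-ol | OC[C@@]1(C)[C@@H](O)CC[C@@]2(C)[C@H]1CCC(=C)[C@@H]2Cc1cc(OC)ccc1OC | intermediate
14 | cyclic thionocarbonate (1,3-dioxane-2-thione) bridging O3 and the C4 CH2O of 13 | S=C1OC[C@@]2(C)[C@@H](O1)CC[C@@]3(C)[C@H]2CCC(=C)[C@@H]3Cc1cc(OC)ccc1OC | intermediate
15 | O-(decalin-4β-ylmethyl) S-tributylstannyl thiocarbonate, C3 deoxygenated | CCCC[Sn](CCCC)(CCCC)SC(=O)OC[C@@]1(C)CCC[C@@]2(C)[C@H]1CCC(=C)[C@@H]2Cc1cc(OC)ccc1OC | intermediate (not isolated)
16 | [9β-(2,5-dimethoxybenzyl)-4α,10β-dimethyl-8-methylidene-5α-decalin-4β-yl]methanol | OC[C@@]1(C)CCC[C@@]2(C)[C@H]1CCC(=C)[C@@H]2Cc1cc(OC)ccc1OC | intermediate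
17 | 9β-(2,5-dimethoxybenzyl)-4α,10β-dimethyl-8-methylidene-5α-decalin-4β-carbaldehyde | O=C[C@@]1(C)CCC[C@@]2(C)[C@H]1CCC(=C)[C@@H]2Cc1cc(OC)ccc1OC | intermediate
18 | 4β-ethynyl-9β-(2,5-dimethoxybenzyl)-4α,10β-dimethyl-8-methylidene-5α-decalin | C#C[C@@]1(C)CCC[C@@]2(C)[C@H]1CCC(=C)[C@@H]2Cc1cc(OC)ccc1OC | intermediate
19 | 4β-ethynyl-9α-(2,5-dimethoxybenzyl)-4α,8β,9β-trimethyl-Δ5(10)-octalin | C#C[C@@]1(C)CCCC2=C1CC[C@H](C)[C@@]2(C)Cc1cc(OC)ccc1OC | intermediate
20 | (E)-2-(octalin-4β-yl)ethenyldicyclohexylborane derived from 19 | C1CCC(CC1)B(/C=C/[C@@]1(C)CCCC2=C1CC[C@H](C)[C@@]2(C)Cc1cc(OC)ccc1OC)C1CCCCC1 | intermediate (not isolated)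
21 | 2-[9α-(2,5-dimethoxybenzyl)-4α,8β,9β-trimethyl-Δ5(10)-octalin-4β-yl]acetaldehyde | O=CC[C@@]1(C)CCCC2=C1CC[C@H](C)[C@@]2(C)Cc1cc(OC)ccc1OC | intermediate
22 | 2-methylcyclohex-2-en-1-one | CC1=CCCCC1=O | starting material
23 | (S)-2-methylcyclohex-2-en-1-ol | CC1=CCCC[C@@H]1O | intermediate
24 | (S)-tert-butyldimethyl[(2-methylcyclohex-2-en-1-yl)oxy]silane | CC1=CCCC[C@@H]1O[Si](C)(C)C(C)(C)C | intermediate
25 | (S)-4-(tert-butyldimethylsilyloxy)-3-methylcyclohex-2-en-1-one | CC1=CC(=O)CC[C@@H]1O[Si](C)(C)C(C)(C)C | intermediate
26 | 5-bromo-2-methylpent-2-ene (homoprenyl bromide) | CC(C)=CCCBr | starting material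
27 | (4-methylpent-3-en-1-yl)magnesium bromide | CC(C)=CCC[Mg]Br | intermediate (not isolated)
28 | bromomagnesium enolate of the conjugate adduct (C6′–O, C6′=C1′; C2′ methyl cis to silyloxy, homoprenyl trans) | Br[Mg]OC1=C[C@](C)(CCC=C(C)C)[C@@H](O[Si](C)(C)C(C)(C)C)CC1 | intermediate (not isolated)
29 | ring A ketone (C6′=O) with C3′ silyloxy, C2′ methyl cis to it and homoprenyl trans, bearing at C1′ a CH(OH)–CH2 arm to C4β of the octalin; C1′ and carbinol configurations as expected from a closed transition state, both erased in step 18 | O=C1CC[C@H](O[Si](C)(C)C(C)(C)C)[C@@](C)(CCC=C(C)C)[C@@H]1[C@H](O)C[C@@]1(C)CCCC2=C1CC[C@H](C)[C@@]2(C)Cc1cc(OC)ccc1OC | intermediate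
30 | methanesulfonate of 29 | O=C1CC[C@H](O[Si](C)(C)C(C)(C)C)[C@@](C)(CCC=C(C)C)[C@@H]1[C@H](OS(C)(=O)=O)C[C@@]1(C)CCCC2=C1CC[C@H](C)[C@@]2(C)Cc1cc(OC)ccc1OC | intermediate (not isolated)
31 | alkylidene ketone, C1′=T2 double bond, mixture of alkene isomers | O=C1CC[C@H](O[Si](C)(C)C(C)(C)C)[C@@](C)(CCC=C(C)C)C1=CC[C@@]1(C)CCCC2=C1CC[C@H](C)[C@@]2(C)Cc1cc(OC)ccc1OC | intermediate
32 | ring A ketone with saturated T1–T2 tether; tether at C1′ cis to the C2′ methyl, trans to homoprenyl | O=C1CC[C@H](O[Si](C)(C)C(C)(C)C)[C@@](C)(CCC=C(C)C)[C@@H]1CC[C@@]1(C)CCCC2=C1CC[C@H](C)[C@@]2(C)Cc1cc(OC)ccc1OC | intermediate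
33 | C6′-methylidene compound: bis-methyl ether and C3′ silyl ether of the desulfated target | C=C1CC[C@H](O[Si](C)(C)C(C)(C)C)[C@@](C)(CCC=C(C)C)[C@@H]1CC[C@@]1(C)CCCC2=C1CC[C@H](C)[C@@]2(C)Cc1cc(OC)ccc1OC | intermediate
34 | 2-substituted 1,4-benzoquinone corresponding to 33 | C=C1CC[C@H](O[Si](C)(C)C(C)(C)C)[C@@](C)(CCC=C(C)C)[C@@H]1CC[C@@]1(C)CCCC2=C1CC[C@H](C)[C@@]2(C)CC1=CC(=O)C=CC1=O | intermediate
35 | hydroquinone corresponding to 34 | C=C1CC[C@H](O[Si](C)(C)C(C)(C)C)[C@@](C)(CCC=C(C)C)[C@@H]1CC[C@@]1(C)CCCC2=C1CC[C@H](C)[C@@]2(C)Cc1cc(O)ccc1O | intermediate (not isolated)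
36 | C3′ O-tert-butyldimethylsilyl ether of the target hydrogen sulfate (sulfate on the oxygen meta to the side chain) | C=C1CC[C@H](O[Si](C)(C)C(C)(C)C)[C@@](C)(CCC=C(C)C)[C@@H]1CC[C@@]1(C)CCCC2=C1CC[C@H](C)[C@@]2(C)Cc1cc(OS(=O)(=O)O)ccc1O | intermediate
37 | 4-hydroxy-3-{[(1R,2S,5R)-5-{2-[(1R,2S,3S)-3-hydroxy-2-methyl-6-methylidene-2-(4-methylpent-3-en-1-yl)cyclohexyl]ethyl}-1,2,5-trimethyl-1,2,3,4,5,6,7,8-octahydronaphthalen-1-yl]methyl}phenyl hydrogen sulfate | C=C1CC[C@H](O)[C@@](C)(CCC=C(C)C)[C@@H]1CC[C@@]1(C)CCCC2=C1CC[C@H](C)[C@@]2(C)Cc1cc(OS(=O)(=O)O)ccc1O | target

## Step count and least certain steps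

Total step count: 23. Longest linear sequence: 19 steps (1, 2, 3, 5 to 13, 17 to 23); steps 4 and 14 to 16 are side branches.

Step 6 (key step). Most likely failure: poor facial selectivity. The C4 radical is planar and the stereogenic unit that must bias it sits in the ester, three bonds away, so the two chair–chair folds leading to enantiomeric decalin cores may not be well differentiated. A second weakness is loss of material when the monocyclic radical is oxidised before the second ring closes. Fallback: give up auxiliary control and resolve. Setting out from 6 and 7, the dianion of 7 (NaH, n-BuLi) is alkylated with 6 to give the ethyl keto ester F1. The same Mn(OAc)3/Cu(OAc)2 pair cyclises it to the racemic ethyl decalin keto ester F2. LiAlH4 reduces F2 to the racemate of 13, and the enantiomers are separated by preparative chromatography on a chiral stationary phase. The route is rejoined at 13.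

Step 12. Most likely failure: interception of the cations. The C8, C9 and C10 cations are generated next to an electron-rich arene and an ethynyl group. Ring closure of the arene onto C8, capture by the alkyne, or arrest of the cascade at isomerised alkenes would divert material, because each 1,2-shift has to outrun these processes. Fallback: change the order, so that the rearrangement runs on a substrate whose C4 arm is a plain acetoxymethyl group and the alkyne is made afterwards. Setting out from 16, Ac2O/pyridine gives the decalin acetate F3, BF3·OEt2 gives the rearranged octalin acetate F4, K2CO3/MeOH gives the octalin methanol F5, and Dess–Martin oxidation gives the octalin carbaldehyde F6. The Ohira–Bestmann reagent then converts F6 into 19, where the route is rejoined.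

Step 17. Most likely failure: proton transfer in place of C–C bond formation. The magnesium enolate is hindered (its carbon adjoins the new quaternary centre) and the aldehyde is enolisable, so deprotonation of 21 and return of the simple conjugate adduct may win; the conjugate addition itself is slowed by β,β-disubstitution. Fallback: separate the two events. Setting out from 25 and 27, the conjugate addition is run in the presence of TMSCl to give the trimethylsilyl enol ether F7, which is isolated. F7 is then joined to 21 in a Mukaiyama aldol addition (BF3·OEt2, CH2Cl2, −78 °C), returning to the route at 29.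

Step 19. Most likely failure: poor facial selectivity in the protonation at C1′, with a thermodynamic preference that may be small. The equatorial tether is gauche to both substituents of the neighbouring quaternary carbon, so the energy gap to the axial epimer is not large. Fallback: kinetic control through an isolated enol derivative. Setting out from 31, 1,4-hydrosilylation (Et3SiH, RhCl(PPh3)3 cat.) gives the triethylsilyl enol ether F8. The lithium enolate released from F8 by MeLi at −78 °C is protonated with 2,6-di-tert-butyl-4-methylphenol from the face opposite to the axial C2′ methyl. The route is rejoined at 32, where a minor epimer can still be separated and re-equilibrated.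

Step 22. Most likely failure: over-sulfation or sulfation at the hindered oxygen, made worse because regioisomeric sulfate salts are hard to separate. Fallback: a protected sulfate. Setting out from 35, 2,2,2-trichloroethyl chlorosulfate (Et3N, DMAP, THF) gives the neutral trichloroethyl aryl sulfate F9, which can be purified on silica. Zn and HCO2NH4 in MeOH then remove the trichloroethyl group and return the route at 36.

## Further compounds

F1 | step 6 | ethyl (6E,10E)-12-(2,5-dimethoxyphenyl)-2,6,10-trimethyl-3-oxododeca-6,10-dienoate | CCOC(=O)C(C)C(=O)CC/C(C)=C/CC/C(C)=C/Cc1cc(OC)ccc1OC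
F2 | step 6 | racemic ethyl 9β-(2,5-dimethoxybenzyl)-4α,10β-dimethyl-8-methylidene-3-oxo-5α-decalin-4β-carboxylate (relative configuration shown) | CCOC(=O)[C@@]1(C)C(=O)CC[C@@]2(C)[C@H]1CCC(=C)[C@@H]2Cc1cc(OC)ccc1OC
F3 | step 12 | [9β-(2,5-dimethoxybenzyl)-4α,10β-dimethyl-8-methylidene-5α-decalin-4β-yl]methyl acetate | CC(=O)OC[C@@]1(C)CCC[C@@]2(C)[C@H]1CCC(=C)[C@@H]2Cc1cc(OC)ccc1OC
F4 | step 12 | [9α-(2,5-dimethoxybenzyl)-4α,8β,9β-trimethyl-Δ5(10)-octalin-4β-yl]methyl acetate | CC(=O)OC[C@@]1(C)CCCC2=C1CC[C@H](C)[C@@]2(C)Cc1cc(OC)ccc1OC
F5 | step 12 | [9α-(2,5-dimethoxybenzyl)-4α,8β,9β-trimethyl-Δ5(10)-octalin-4β-yl]methanol | OC[C@@]1(C)CCCC2=C1CC[C@H](C)[C@@]2(C)Cc1cc(OC)ccc1OC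
F6 | step 12 | 9α-(2,5-dimethoxybenzyl)-4α,8β,9β-trimethyl-Δ5(10)-octalin-4β-carbaldehyde | O=C[C@@]1(C)CCCC2=C1CC[C@H](C)[C@@]2(C)Cc1cc(OC)ccc1OC
F7 | step 17 | trimethylsilyl enol ether of the conjugate adduct of 25 and 27 | C[Si](C)(C)OC1=C[C@](C)(CCC=C(C)C)[C@@H](O[Si](C)(C)C(C)(C)C)CC1
F8 | step 19 | triethylsilyl enol ether of 32 (C6′–O, C6′=C1′) | CC[Si](CC)(CC)OC1=C(CC[C@@]2(C)CCCC3=C2CC[C@H](C)[C@@]3(C)Cc2cc(OC)ccc2OC)[C@](C)(CCC=C(C)C)[C@@H](O[Si](C)(C)C(C)(C)C)CC1
F9 | step 22 | 2,2,2-trichloroethyl aryl sulfate of 35 at the oxygen meta to the side chain | C=C1CC[C@H](O[Si](C)(C)C(C)(C)C)[C@@](C)(CCC=C(C)C)[C@@H]1CC[C@@]1(C)CCCC2=C1CC[C@H](C)[C@@]2(C)Cc1cc(OS(=O)(=O)OCC(Cl)(Cl)Cl)ccc1O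
A1 | alternative 1 | 6-[2-(tert-butyldimethylsilyloxy)ethyl]-6-methyl-1-vinylcyclohex-1-ene with the ring B quaternary configuration | CC(C)(C)[Si](C)(C)OCC[C@@]1(C)CCCC=C1C=C
A2 | alternative 1 | tiglic aldehyde, (E)-2-methylbut-2-enal | C/C=C(\C)C=O
A3 | alternative 1 | ring C aldehyde cycloadduct (alkene at C5=C6, angular hydrogen at C10) | CC(C)(C)[Si](C)(C)OCC[C@@]1(C)CCC[C@@H]2C1=CC[C@H](C)[C@@]2(C)C=O
A4 | alternative 2 | aldol adduct holding the whole carbon skeleton (identical with 29) | O=C1CC[C@H](O[Si](C)(C)C(C)(C)C)[C@@](C)(CCC=C(C)C)[C@@H]1[C@H](O)C[C@@]1(C)CCCC2=C1CC[C@H](C)[C@@]2(C)Cc1cc(OC)ccc1OC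
A5 | alternative 3 | ring B enol triflate with C4 methyl and vinyl and a tethered (E)-trisubstituted styrene | C=C[C@@]1(C)CCCC(OS(=O)(=O)C(F)(F)F)=C1CC[C@H](C)/C(C)=C/c1cc(OC)ccc1OC
A6 | alternative 3 | 4β-vinyl-9α-(2,5-dimethoxybenzyl)-4α,8β,9β-trimethyl-Δ5(10)-octalin | C=C[C@@]1(C)CCCC2=C1CC[C@H](C)[C@@]2(C)Cc1cc(OC)ccc1OC
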